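Ring A is not carried through the synthesis but grown in one operation onto a preformed, enantiopure ring C, from a diazo ketone and a siloxyalkyne that carries the side-chain carbinol. The C4a=C8a bond of the dihydropyranone (ring C) serves as the vinyl arm of a vinylketene made by photochemical Wolff rearrangement. [2+2] addition of the ynol ether, 4π opening and 6π closure then give the hexasubstituted ring A, with 5-OH, the C6 side chain, 7-O-silyl and 8-prenyl placed by connectivity alone. The precursor is a (2S)-2-aryl-6-acyl-2,3-dihydropyran-4-one whose acyl group holds the diazo carbon and the prenyl CH2. One buffered fluoride treatment frees the three hydroxyls.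

Key step: step 10

Assumption: the target is (2S) at C2 of ring C and (R) at the side-chain carbinol. The facial sense of the two catalytic asymmetric additions (steps 3 and 7) is taken from the accepted transition-state models and has to be confirmed on the first batch; the antipodal ligand or acid is used if it proves opposite. Flavanone numbering is used (O1, C2, C3, C4, C4a, C5 to C8, C8a; ring A benzene, ring B 4-hydroxyphenyl, ring C pyranone).

Step 1
Reactants: 1 4-hydroxybenzaldehyde
Product: 2 4-(triisopropylsilyloxy)benzaldehyde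
Conditions: i-Pr3SiCl, imidazole, DMF, rt
Reagents that add atoms: chlorotriisopropylsilane, CC(C)[Si](Cl)(C(C)C)C(C)C
Why: Imidazole-promoted silylation masks the phenol as a bulky aryl silyl ether that should survive the Lewis acid, organometallic and amide-base steps and fall to fluoride at the end.

Step 2
Reactants: 3 ethyl 2,4-dioxopentanoate
Product: 4 ethyl (2Z)-2,4-bis(trimethylsilyloxy)penta-2,4-dienoate
Conditions: Me3SiOTf (2.3 equiv), Et3N, Et2O, 0 °C → rt
Reagents that add atoms: trimethylsilyl trifluoromethanesulfonate, C[Si](C)(C)OS(=O)(=O)C(F)(F)F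
Why: Double soft enolisation and O-silylation of the enolised 1,3-dicarbonyl compound should give the 1,3-bis(silyl enol ether), whose terminal CH2 is the nucleophilic site, as with other bis-silyl dienol ethers.

Step 3
Reactants: 2 4-(triisopropylsilyloxy)benzaldehyde; 4 ethyl (2Z)-2,4-bis(trimethylsilyloxy)penta-2,4-dienoate
Product: 6 ethyl (2S)-4-oxo-2-[4-(triisopropylsilyloxy)phenyl]-2,3-dihydro-4H-pyran-6-carboxylate, via silylated aldol adduct 5 (not isolated)
Conditions: (S)-1,1′-bi-2-naphthol (20 mol %), Ti(OiPr)4 (20 mol %), 4 Å MS, THF, −78 → −20 °C; then CF3CO2H, CH2Cl2, 0 °C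
Reagents that add atoms: none
Why: Catalytic asymmetric vinylogous Mukaiyama aldol addition of the terminal carbon of the dienol ether to the aldehyde on the binaphtholate–titanium complex, expected to attack the Si face and so set C2 as S, is followed by acid desilylation, hemiketalisation of the benzylic oxygen onto the 2-oxo group and dehydration to the vinylogous ester, the cyclisation mode of Danishefsky-type aldol adducts.

Step 4
Reactants: 6 ethyl (2S)-4-oxo-2-[4-(triisopropylsilyloxy)phenyl]-2,3-dihydro-4H-pyran-6-carboxylate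
Product: 7 (2S)-N-methoxy-N-methyl-4-oxo-2-[4-(triisopropylsilyloxy)phenyl]-2,3-dihydro-4H-pyran-6-carboxamide
Conditions: MeNH(OMe)·HCl, AlMe3, CH2Cl2, 0 °C → rt
Reagents that add atoms: N,O-dimethylhydroxylamine hydrochloride, CNOC.Cl
Why: Aluminium amide aminolysis of the activated ester (Weinreb amide formation) runs under Lewis acidic, non-basic conditions that should neither enolise C3 nor open the vinylogous ester.

Step 5
Reactants: 7 (2S)-N-methoxy-N-methyl-4-oxo-2-[4-(triisopropylsilyloxy)phenyl]-2,3-dihydro-4H-pyran-6-carboxamide; 8 5-bromo-2-methylpent-2-ene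
Product: 10 (2S)-6-(5-methylhex-4-enoyl)-2-[4-(triisopropylsilyloxy)phenyl]-2,3-dihydro-4H-pyran-4-one, via homoprenylmagnesium bromide 9 (not isolated)
Conditions: 8, Mg, THF, rt; then 7, THF, −78 → −40 °C; aq NH4Cl
Reagents that add atoms: none
Why: Grignard addition to the Weinreb amide stops at the chelated tetrahedral intermediate and gives the ketone on work-up; at low temperature the chelating amide on the electron-poor C6 should react before the deactivated vinylogous ester carbonyl.

Step 6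
Reactants: 10 (2S)-6-(5-methylhex-4-enoyl)-2-[4-(triisopropylsilyloxy)phenyl]-2,3-dihydro-4H-pyran-4-one
Product: 12 2-diazo-5-methyl-1-{(2S)-4-oxo-2-[4-(triisopropylsilyloxy)phenyl]-2,3-dihydro-4H-pyran-6-yl}hex-4-en-1-one, via trifluoroacetyl diketone 11 (not isolated)
Conditions: LiN(SiMe3)2, THF, −78 °C; CF3CO2CH2CF3, −78 °C; then 4-AcNHC6H4SO2N3, Et3N, H2O, MeCN, rt
Reagents that add atoms: 4-acetamidobenzenesulfonyl azide, CC(=O)Nc1ccc(cc1)S(=O)(=O)N=[N+]=[N-]
Why: Detrifluoroacetylative diazo transfer (a Regitz-type transfer after kinetic trifluoroacetylation) should work because the unhindered CH2 beside the cross-conjugated exocyclic ketone is expected to be deprotonated before the more hindered, less acidic C3–H2 of the vinylogous ester, and the acidic 1,3-diketone then reacts with the sulfonyl azide under mild amine base with loss of the trifluoroacetyl group.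

Step 7
Reactants: 13 2-methylprop-2-enal
Product: 14 (3R)-2-methylhex-1-en-5-yn-3-ol
Conditions: allenyl-B(pin), (R)-3,3′-bis(2,4,6-triisopropylphenyl)-1,1′-binaphthyl-2,2′-diyl hydrogen phosphate (5 mol %), 4 Å MS, toluene, −20 °C
Reagents that add atoms: allenylboronic acid pinacol ester, C=C=CB1OC(C)(C)C(C)(C)O1
Why: Chiral phosphoric acid-catalysed propargylation of the enal by the allenylboronate through a closed six-membered SE2′ transition state should give the homopropargylic alcohol, the (R)-acid being expected to direct attack to the Re face and so give the (R)-carbinol.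

Step 8
Reactants: 14 (3R)-2-methylhex-1-en-5-yn-3-ol
Product: 15 tert-butyl(dimethyl){[(3R)-2-methylhex-1-en-5-yn-3-yl]oxy}silane
Conditions: t-BuMe2SiCl, imidazole, DMF, rt
Reagents that add atoms: tert-butyldimethylsilyl chloride, CC(C)(C)[Si](C)(C)Cl
Why: Standard silylation of the secondary alcohol protects it from the strong bases of the next step and from the ketene in the annulation.

Step 9
Reactants: 15 tert-butyl(dimethyl){[(3R)-2-methylhex-1-en-5-yn-3-yl]oxy}silane
Product: 17 tert-butyl(dimethyl){[(3R)-2-methyl-6-(triisopropylsilyloxy)hex-1-en-5-yn-3-yl]oxy}silane, via lithium ynolate 16 (not isolated)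
Conditions: n-BuLi, THF, −78 °C; t-BuOOLi (from t-BuOOH and LiN(SiMe3)2), −78 → 0 °C; then i-Pr3SiOTf, −78 °C
Reagents that add atoms: tert-butyl hydroperoxide, CC(C)(C)OO; triisopropylsilyl trifluoromethanesulfonate, CC(C)[Si](OS(=O)(=O)C(F)(F)F)(C(C)C)C(C)C
Why: Oxidation of the metallated alkyne carbon by lithium tert-butyl peroxide gives the ynolate, which the bulky silyl triflate traps on oxygen (the ynolate route to siloxyalkynes); the silyloxy group sits two atoms from the ynolate carbon, so neither elimination nor epimerisation is expected.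

Step 10
Reactants: 12 2-diazo-5-methyl-1-{(2S)-4-oxo-2-[4-(triisopropylsilyloxy)phenyl]-2,3-dihydro-4H-pyran-6-yl}hex-4-en-1-one; 17 tert-butyl(dimethyl){[(3R)-2-methyl-6-(triisopropylsilyloxy)hex-1-en-5-yn-3-yl]oxy}silane
Product: 22 (2S)-6-[(2R)-2-(tert-butyldimethylsilyloxy)-3-methylbut-3-enyl]-5-hydroxy-8-(3-methylbut-2-enyl)-7-(triisopropylsilyloxy)-2-[4-(triisopropylsilyloxy)phenyl]chroman-4-one, via vinylketene 18 (not isolated), via cyclobutenone 19 (not isolated), via dienylketene 20 (not isolated), via cyclohexadienone 21 (not isolated)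
Conditions: 17 (1.3 equiv), degassed ClCH2CH2Cl (0.05 M), hν (390–405 nm LEDs, borosilicate glass), 20 °C; then 80 °C
Reagents that add atoms: none
Why: Excitation of the diazo ketone expels N2 while the pyranyl carbon migrates from the carbonyl carbon to the diazo carbon (photochemical Wolff rearrangement, C8–C8a), and the resulting vinylketene adds the siloxyalkyne in a [2+2] cycloaddition in which the nucleophilic, chain-bearing alkyne carbon bonds to the ketene carbonyl carbon (C5–C6) and the oxygen-bearing carbon to the ketene α-carbon (C7–C8). On heating, the cyclobutenone opens by 4π conrotation to the dienylketene, ring A closes by 6π disrotatory electrocyclisation of the ketene carbon onto the pyranone α-carbon (C4a–C5), and the dienone, whose C4a–H lies between two carbonyls, enolises to the phenol hydrogen-bonded to C4=O. The closest known reaction is the Danheiser benzannulation of α-diazo enones with siloxyalkynes. No stereocentre remains from the step (the quaternary carbon of 19 and C4a of 21 are transient), and C2 and the side-chain carbinol lie away from every bond that forms. The step needs regioselectivity, given by the polarity match of ynol ether and ketene, and preference for the Wolff shift over hydrogen migration from the allylic CH2, which direct long-wavelength excitation without metal or sensitiser and immediate capture by excess alkyne should favour. The siloxyalkyne is far more nucleophilic than the prenyl and isopropenyl alkenes, and because C4=O and the ketene sit on opposite sides of the C4a=C8a bond, only the carbocyclic 6π closure is geometrically possible.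

Step 11
Reactants: 22 (2S)-6-[(2R)-2-(tert-butyldimethylsilyloxy)-3-methylbut-3-enyl]-5-hydroxy-8-(3-methylbut-2-enyl)-7-(triisopropylsilyloxy)-2-[4-(triisopropylsilyloxy)phenyl]chroman-4-one
Product: 23 (2S)-5,7-dihydroxy-6-[(2R)-2-hydroxy-3-methylbut-3-enyl]-2-(4-hydroxyphenyl)-8-(3-methylbut-2-enyl)chroman-4-one
Conditions: Bu4NF, AcOH (1:1, excess), THF, 0 °C → rt
Reagents that add atoms: none
Why: Fluoride cleaves the two aryl silyl ethers and the secondary silyl ether, and the acetic acid buffer keeps the medium from turning basic, which should prevent retro-oxa-Michael opening of the flavanone (loss of C2 configuration) and leave the prenyl group and the allylic alcohol untouched.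

Compound list
1 | 4-hydroxybenzaldehyde | O=Cc1ccc(O)cc1 | starting material
2 | 4-(triisopropylsilyloxy)benzaldehyde | O=Cc1ccc(O[Si](C(C)C)(C(C)C)C(C)C)cc1 | intermediate
3 | ethyl 2,4-dioxopentanoate | CCOC(=O)C(=O)CC(C)=O | starting material
4 | ethyl (2Z)-2,4-bis(trimethylsilyloxy)penta-2,4-dienoate | CCOC(=O)/C(O[Si](C)(C)C)=C/C(=C)O[Si](C)(C)C | intermediate
5 | ethyl (2Z,6S)-4-oxo-6-[4-(triisopropylsilyloxy)phenyl]-2,6-bis(trimethylsilyloxy)hex-2-enoate | CCOC(=O)/C(O[Si](C)(C)C)=C/C(=O)C[C@H](O[Si](C)(C)C)c1ccc(O[Si](C(C)C)(C(C)C)C(C)C)cc1 | intermediate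
6 | ethyl (2S)-4-oxo-2-[4-(triisopropylsilyloxy)phenyl]-2,3-dihydro-4H-pyran-6-carboxylate | CCOC(=O)C1=CC(=O)C[C@@H](c2ccc(O[Si](C(C)C)(C(C)C)C(C)C)cc2)O1 | intermediate
7 | (2S)-N-methoxy-N-methyl-4-oxo-2-[4-(triisopropylsilyloxy)phenyl]-2,3-dihydro-4H-pyran-6-carboxamide | CON(C)C(=O)C1=CC(=O)C[C@@H](c2ccc(O[Si](C(C)C)(C(C)C)C(C)C)cc2)O1 | intermediate
8 | 5-bromo-2-methylpent-2-ene | CC(C)=CCCBr | starting material
9 | (4-methylpent-3-en-1-yl)magnesium bromide | CC(C)=CCC[Mg]Br | intermediate
10 | (2S)-6-(5-methylhex-4-enoyl)-2-[4-(triisopropylsilyloxy)phenyl]-2,3-dihydro-4H-pyran-4-one | CC(C)=CCCC(=O)C1=CC(=O)C[C@@H](c2ccc(O[Si](C(C)C)(C(C)C)C(C)C)cc2)O1 | intermediate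
11 | 4,4,4-trifluoro-2-(3-methylbut-2-enyl)-1-{(2S)-4-oxo-2-[4-(triisopropylsilyloxy)phenyl]-2,3-dihydro-4H-pyran-6-yl}butane-1,3-dione (enolised, C2 undefined) | CC(C)=CCC(C(=O)C(F)(F)F)C(=O)C1=CC(=O)C[C@@H](c2ccc(O[Si](C(C)C)(C(C)C)C(C)C)cc2)O1 | intermediate
12 | 2-diazo-5-methyl-1-{(2S)-4-oxo-2-[4-(triisopropylsilyloxy)phenyl]-2,3-dihydro-4H-pyran-6-yl}hex-4-en-1-one | CC(C)=CCC(=[N+]=[N-])C(=O)C1=CC(=O)C[C@@H](c2ccc(O[Si](C(C)C)(C(C)C)C(C)C)cc2)O1 | intermediate
13 | 2-methylprop-2-enal | C=C(C)C=O | starting material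
14 | (3R)-2-methylhex-1-en-5-yn-3-ol | C=C(C)[C@H](O)CC#C | intermediate
15 | tert-butyl(dimethyl){[(3R)-2-methylhex-1-en-5-yn-3-yl]oxy}silane | C=C(C)[C@H](O[Si](C)(C)C(C)(C)C)CC#C | intermediate
16 | lithium (4R)-4-(tert-butyldimethylsilyloxy)-5-methylhex-5-en-1-yn-1-olate | C=C(C)[C@H](O[Si](C)(C)C(C)(C)C)CC#C[O-].[Li+] | intermediate
17 | tert-butyl(dimethyl){[(3R)-2-methyl-6-(triisopropylsilyloxy)hex-1-en-5-yn-3-yl]oxy}silane | C=C(C)[C@H](O[Si](C)(C)C(C)(C)C)CC#CO[Si](C(C)C)(C(C)C)C(C)C | intermediate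
18 | 5-methyl-2-{(2S)-4-oxo-2-[4-(triisopropylsilyloxy)phenyl]-2,3-dihydro-4H-pyran-6-yl}hexa-1,4-dien-1-one (vinylketene) | CC(C)=CCC(=C=O)C1=CC(=O)C[C@@H](c2ccc(O[Si](C(C)C)(C(C)C)C(C)C)cc2)O1 | intermediate
19 | 2-[(2R)-2-(tert-butyldimethylsilyloxy)-3-methylbut-3-enyl]-4-(3-methylbut-2-enyl)-4-{(2S)-4-oxo-2-[4-(triisopropylsilyloxy)phenyl]-2,3-dihydro-4H-pyran-6-yl}-3-(triisopropylsilyloxy)cyclobut-2-en-1-one (both C4 epimers) | C=C(C)[C@H](O[Si](C)(C)C(C)(C)C)CC1=C(O[Si](C(C)C)(C(C)C)C(C)C)C(CC=C(C)C)(C2=CC(=O)C[C@@H](c3ccc(O[Si](C(C)C)(C(C)C)C(C)C)cc3)O2)C1=O | intermediate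
20 | (3E)-2-[(2R)-2-(tert-butyldimethylsilyloxy)-3-methylbut-3-enyl]-7-methyl-4-{(2S)-4-oxo-2-[4-(triisopropylsilyloxy)phenyl]-2,3-dihydro-4H-pyran-6-yl}-3-(triisopropylsilyloxy)octa-1,3,6-trien-1-one (dienylketene, pyranyl cis to the ketene carbon) | C=C(C)[C@H](O[Si](C)(C)C(C)(C)C)CC(=C=O)/C(O[Si](C(C)C)(C(C)C)C(C)C)=C(\C1=CC(=O)C[C@@H](c2ccc(O[Si](C(C)C)(C(C)C)C(C)C)cc2)O1)CC=C(C)C | intermediate
21 | (2S)-6-[(2R)-2-(tert-butyldimethylsilyloxy)-3-methylbut-3-enyl]-8-(3-methylbut-2-enyl)-7-(triisopropylsilyloxy)-2-[4-(triisopropylsilyloxy)phenyl]-2,3-dihydro-4aH-chromene-4,5-dione (keto tautomer, C4a undefined) | C=C(C)[C@H](O[Si](C)(C)C(C)(C)C)CC1=C(O[Si](C(C)C)(C(C)C)C(C)C)C(CC=C(C)C)=C2O[C@H](c3ccc(O[Si](C(C)C)(C(C)C)C(C)C)cc3)CC(=O)C2C1=O | intermediate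
22 | (2S)-6-[(2R)-2-(tert-butyldimethylsilyloxy)-3-methylbut-3-enyl]-5-hydroxy-8-(3-methylbut-2-enyl)-7-(triisopropylsilyloxy)-2-[4-(triisopropylsilyloxy)phenyl]chroman-4-one | C=C(C)[C@H](O[Si](C)(C)C(C)(C)C)Cc1c(O[Si](C(C)C)(C(C)C)C(C)C)c(CC=C(C)C)c2c(c1O)C(=O)C[C@@H](c1ccc(O[Si](C(C)C)(C(C)C)C(C)C)cc1)O2 | intermediate
23 | (2S)-5,7-dihydroxy-6-[(2R)-2-hydroxy-3-methylbut-3-enyl]-2-(4-hydroxyphenyl)-8-(3-methylbut-2-enyl)chroman-4-one | C=C(C)[C@H](O)Cc1c(O)c(CC=C(C)C)c2c(c1O)C(=O)C[C@@H](c1ccc(O)cc1)O2 | target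

Total step count: 11. Longest linear sequence: 7 steps (1, 3, 4, 5, 6, 10, 11).

Steps most likely to fail

Step 10. Hydrogen migration from the allylic CH2 to the carbene centre, or intramolecular dipolar addition of the diazo group to the prenyl alkene, may outrun the Wolff shift, and a slow [2+2] capture would let the ketene dimerise. The fallback removes the allylic CH2 from the diazo carbon and adds the 8-prenyl group after ring A is made; it sets out from 7 and comes back at 22. MeMgBr (THF, −78 °C) should convert 7 into the methyl ketone (2S)-6-acetyl-2-[4-(triisopropylsilyloxy)phenyl]-2,3-dihydro-4H-pyran-4-one F1. Trifluoroacetylation as in step 6 should give the trifluoroacetyl diketone F2, and diazo transfer the diazomethyl ketone (2S)-6-(diazoacetyl)-2-[4-(triisopropylsilyloxy)phenyl]-2,3-dihydro-4H-pyran-4-one F3, the substrate type for which this benzannulation is established and in which no hydrogen shift is possible. Irradiation with 17 and heating as in step 10 should give the 8-unsubstituted chromanone F4. N-Iodosuccinimide (CH2Cl2, 0 °C) should iodinate C8, the only free position of ring A and para to the 5-hydroxyl, to the 8-iodochromanone F5. Stille coupling with tributyl(3-methylbut-2-enyl)stannane (Pd(PPh3)4, DMF, 90 °C) should then give 22.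

Step 6. Enolisation at C3 of the pyranone may compete with enolisation of the exocyclic ketone, leading to misplaced diazo transfer and to base-induced retro-oxa-Michael opening with erosion of the C2 configuration. The fallback fixes the diazo carbon through an enamine and forms no pyranone enolate; it sets out from 6, comes back at 12 and also bypasses steps 4 and 5.
- Me3SnOH (ClCH2CH2Cl, 70 °C) should hydrolyse 6 to the acid (2S)-4-oxo-2-[4-(triisopropylsilyloxy)phenyl]-2,3-dihydro-4H-pyran-6-carboxylic acid F6.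
- 1-Chloro-N,N,2-trimethylprop-1-en-1-amine (CH2Cl2, 0 °C) should give the acid chloride F7 under neutral conditions.
- Separately, Grignard reagent 9 (from 8) and DMF should give 5-methylhex-4-enal F8 (Bouveault formylation), which morpholine and K2CO3 should convert into the enamine 4-[(1E)-5-methylhexa-1,4-dien-1-yl]morpholine F9.
- Stork acylation of F9 with F7 (Et3N, CH2Cl2, 0 °C) should give the enaminone (2S)-6-[5-methyl-2-(morpholin-4-ylmethylidene)hex-4-enoyl]-2-[4-(triisopropylsilyloxy)phenyl]-2,3-dihydro-4H-pyran-4-one F10.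
- 4-AcNHC6H4SO2N3 (MeCN, rt) should add to the enamine double bond and fragment with loss of the sulfonyl formamidine (deformylative diazo transfer on an aminomethylene ketone) to give 12.

Step 3. The ester-substituted dienol ether may be too weak a nucleophile for the catalyst, or facial selectivity may be poor, and acid-induced benzylic ionisation may erode the configuration during cyclisation. The fallback separates the asymmetric step from the chain assembly; it sets out from 2 and comes back at 6. D-Proline (30 mol %, acetone/DMSO, rt) should give the aldol (4S)-4-hydroxy-4-[4-(triisopropylsilyloxy)phenyl]butan-2-one F11, since the L-catalyst is known to give the (R)-aldols of aryl aldehydes. Et3SiCl and imidazole should give the silyl ether (4S)-4-(triethylsilyloxy)-4-[4-(triisopropylsilyloxy)phenyl]butan-2-one F12. Crossed Claisen condensation (LiN(SiMe3)2, THF, −78 °C, then diethyl oxalate) should give ethyl (6S)-2,4-dioxo-6-(triethylsilyloxy)-6-[4-(triisopropylsilyloxy)phenyl]hexanoate F13. CF3CO2H (CH2Cl2, 0 °C) should remove the triethylsilyl group and cyclodehydrate to 6.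

Further compounds
F1 | step 10 | (2S)-6-acetyl-2-[4-(triisopropylsilyloxy)phenyl]-2,3-dihydro-4H-pyran-4-one | CC(=O)C1=CC(=O)C[C@@H](c2ccc(O[Si](C(C)C)(C(C)C)C(C)C)cc2)O1
F2 | step 10 | 4,4,4-trifluoro-1-{(2S)-4-oxo-2-[4-(triisopropylsilyloxy)phenyl]-2,3-dihydro-4H-pyran-6-yl}butane-1,3-dione | O=C(CC(=O)C(F)(F)F)C1=CC(=O)C[C@@H](c2ccc(O[Si](C(C)C)(C(C)C)C(C)C)cc2)O1
F3 | step 10 | (2S)-6-(diazoacetyl)-2-[4-(triisopropylsilyloxy)phenyl]-2,3-dihydro-4H-pyran-4-one | [N-]=[N+]=CC(=O)C1=CC(=O)C[C@@H](c2ccc(O[Si](C(C)C)(C(C)C)C(C)C)cc2)O1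
F4 | step 10 | (2S)-6-[(2R)-2-(tert-butyldimethylsilyloxy)-3-methylbut-3-enyl]-5-hydroxy-7-(triisopropylsilyloxy)-2-[4-(triisopropylsilyloxy)phenyl]chroman-4-one | C=C(C)[C@H](O[Si](C)(C)C(C)(C)C)Cc1c(O[Si](C(C)C)(C(C)C)C(C)C)cc2c(c1O)C(=O)C[C@@H](c1ccc(O[Si](C(C)C)(C(C)C)C(C)C)cc1)O2
F5 | step 10 | (2S)-6-[(2R)-2-(tert-butyldimethylsilyloxy)-3-methylbut-3-enyl]-5-hydroxy-8-iodo-7-(triisopropylsilyloxy)-2-[4-(triisopropylsilyloxy)phenyl]chroman-4-one | C=C(C)[C@H](O[Si](C)(C)C(C)(C)C)Cc1c(O[Si](C(C)C)(C(C)C)C(C)C)c(I)c2c(c1O)C(=O)C[C@@H](c1ccc(O[Si](C(C)C)(C(C)C)C(C)C)cc1)O2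
F6 | step 6 | (2S)-4-oxo-2-[4-(triisopropylsilyloxy)phenyl]-2,3-dihydro-4H-pyran-6-carboxylic acid | OC(=O)C1=CC(=O)C[C@@H](c2ccc(O[Si](C(C)C)(C(C)C)C(C)C)cc2)O1
F7 | step 6 | (2S)-4-oxo-2-[4-(triisopropylsilyloxy)phenyl]-2,3-dihydro-4H-pyran-6-carbonyl chloride | ClC(=O)C1=CC(=O)C[C@@H](c2ccc(O[Si](C(C)C)(C(C)C)C(C)C)cc2)O1
F8 | step 6 | 5-methylhex-4-enal | CC(C)=CCCC=O
F9 | step 6 | 4-[(1E)-5-methylhexa-1,4-dien-1-yl]morpholine | CC(C)=CC/C=C/N1CCOCC1
F10 | step 6 | (2S)-6-[5-methyl-2-(morpholin-4-ylmethylidene)hex-4-enoyl]-2-[4-(triisopropylsilyloxy)phenyl]-2,3-dihydro-4H-pyran-4-one | CC(C)=CCC(=CN1CCOCC1)C(=O)C1=CC(=O)C[C@@H](c2ccc(O[Si](C(C)C)(C(C)C)C(C)C)cc2)O1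
F11 | step 3 | (4S)-4-hydroxy-4-[4-(triisopropylsilyloxy)phenyl]butan-2-one | CC(=O)C[C@H](O)c1ccc(O[Si](C(C)C)(C(C)C)C(C)C)cc1
F12 | step 3 | (4S)-4-(triethylsilyloxy)-4-[4-(triisopropylsilyloxy)phenyl]butan-2-one | CC(=O)C[C@H](O[Si](CC)(CC)CC)c1ccc(O[Si](C(C)C)(C(C)C)C(C)C)cc1
F13 | step 3 | ethyl (6S)-2,4-dioxo-6-(triethylsilyloxy)-6-[4-(triisopropylsilyloxy)phenyl]hexanoate | CCOC(=O)C(=O)CC(=O)C[C@H](O[Si](CC)(CC)CC)c1ccc(O[Si](C(C)C)(C(C)C)C(C)C)cc1
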